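## Retrosynthetic overview
1. End game: acetylation of C9–OH, then fluoride release of the C14 and C15 alcohols. Both esters and the α-methylene lactone are already in place by then.
2. Ten-membered ring (formed last): Nozaki–Hiyama–Kishi closure of C9–C10, a (Z)-alkenyl iodide adding to the C9 aldehyde.
3. Key C7–C8 bond: intermolecular zinc Barbier carbonyl allylation of TBSOCH2CHO (C8–C9) by an (R)-3-(bromomethyl)butenolide (C1–C7, C10–C15). This step reveals the α-methylene-γ-lactone and sets C7 and C8 from C6.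
4. Butenolide ring (formed first): ring-closing metathesis of the 2-(silyloxymethyl)acrylate of an (S)-bis-allylic alcohol.
5. Chain: C6 comes from Sharpless kinetic resolution of an enynol. C4=C5 comes from directed hydroalumination/iodination and a B-alkyl Suzuki coupling (C3–C4). The C10 iodide comes from Wittig olefination, α-iodination and Luche reduction.

Convention: C1–C15 are the germacrane positions of the target (C6 lactone carbinol, C7 ring fusion, C8 methylbutanoate, C9 acetate, C11=C13 exocyclic methylene, C12 lactone carbonyl, C14 on C10, C15 on C4). TBDPS = tert-butyldiphenylsilyl, TBS = tert-butyldimethylsilyl, TES = triethylsilyl. Both ring alkenes of the target are cis within the ring (CIP: 1(10)Z, 4E).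

## Route

Step 1
Reactants: 1 propargyl alcohol
Product: 2 tert-butyl(diphenyl)(prop-2-yn-1-yloxy)silane
Conditions: TBDPSCl, imidazole, CH2Cl2, 0 °C to rt
Reagents that add atoms: tert-butyl(chloro)diphenylsilane (TBDPSCl), CC(C)(C)[Si](Cl)(c1ccccc1)c1ccccc1
Why: Imidazole-promoted O-silylation of a primary alcohol gives a TBDPS ether (future C15–O) that resists the hydride, base, mild acid and short HF treatments used before the last step.

Step 2
Reactants: 2 tert-butyl(diphenyl)(prop-2-yn-1-yloxy)silane; 3 (E)-crotonaldehyde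
Product: 5 racemic (E)-1-(TBDPSO)hept-5-en-2-yn-4-ol, via lithium acetylide 4 (not isolated)
Conditions: n-BuLi, THF, −78 °C; then 3, −78 °C; aq NH4Cl
Reagents that add atoms: none
Why: In this carbonyl alkynylation the lithium acetylide adds 1,2 to the enal and forms the C5–C6 bond, giving the carbinol as a racemate.

Step 3
Reactants: 5 racemic (E)-1-(TBDPSO)hept-5-en-2-yn-4-ol
Product: 6 (4S,5E)-1-(TBDPSO)hept-5-en-2-yn-4-ol
Conditions: Ti(OiPr)4 (15 mol %), L-(+)-diisopropyl tartrate (18 mol %), t-BuOOH (0.6 equiv), 4 Å sieves, CH2Cl2, −20 °C, to about 55–60 % conversion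
Reagents that add atoms: none
Why: In this Sharpless kinetic resolution L-(+)-diisopropyl tartrate directs much faster epoxidation of the (R)-alcohol at its E-propenyl group, so the unreacted (S)-alcohol, which carries the C6 configuration of the target, is recovered in ≥98 % ee (maximum yield 50 %).

Step 4
Reactants: 6 (4S,5E)-1-(TBDPSO)hept-5-en-2-yn-4-ol
Product: 8 (2E,4S,5Z)-7-(TBDPSO)-6-iodohepta-2,5-dien-4-ol, via cyclic alkenylalanate 7 (not isolated)
Conditions: NaAlH2(OCH2CH2OMe)2, THF, 0 °C to rt; then I2, THF, −78 °C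
Reagents that add atoms: iodine, II
Why: Hydroxyl-directed trans-hydroalumination of the propargylic alcohol puts aluminium on C4 in a five-membered oxa-alanate, and iodinolysis with retention places iodine cis to C6, which fixes the C4=C5 geometry without touching C6.

Step 5
Reactants: 8 (2E,4S,5Z)-7-(TBDPSO)-6-iodohepta-2,5-dien-4-ol
Product: 9 (2E,4S,5Z)-7-(TBDPSO)-6-iodo-4-(TESO)hepta-2,5-diene
Conditions: TESCl, imidazole, CH2Cl2, 0 °C
Reagents that add atoms: chlorotriethylsilane (TESCl), CC[Si](Cl)(CC)CC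
Why: This standard O-silylation uses TES because it can later be removed in the presence of the TBDPS ethers.

Step 6
Reactants: 9 (2E,4S,5Z)-7-(TBDPSO)-6-iodo-4-(TESO)hepta-2,5-diene; 10 allyl acetate
Product: 12 (4E,6S,7E)-4-(TBDPSOCH2)-6-(TESO)nona-4,7-dien-1-yl acetate, via B-(3-acetoxypropyl)-9-BBN 11 (not isolated)
Conditions: 10, 9-BBN-H, THF, 0 °C to rt; then aq Cs2CO3, 9, PdCl2(dppf) (5 mol %), AsPh3, DMF, rt
Reagents that add atoms: none
Why: In this B-alkyl Suzuki–Miyaura coupling 9-BBN-H adds anti-Markovnikov to allyl acetate and zerovalent palladium couples the primary alkylborane with the alkenyl iodide with retention, so C3 ends up cis to C6.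

Step 7
Reactants: 12 (4E,6S,7E)-4-(TBDPSOCH2)-6-(TESO)nona-4,7-dien-1-yl acetate
Product: 13 (4E,6S,7E)-4-(TBDPSOCH2)-6-(TESO)nona-4,7-dien-1-ol
Conditions: K2CO3 (0.2 equiv), MeOH, 0 °C to rt
Reagents that add atoms: none
Why: Base-catalysed transesterification removes only the acetate, because the silyl ethers survive K2CO3/MeOH for the short reaction time.

Step 8
Reactants: 13 (4E,6S,7E)-4-(TBDPSOCH2)-6-(TESO)nona-4,7-dien-1-ol
Product: 14 (4E,6S,7E)-4-(TBDPSOCH2)-6-(TESO)nona-4,7-dienal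
Conditions: Dess–Martin periodinane, CH2Cl2, 0 °C to rt
Reagents that add atoms: none
Why: Dess–Martin oxidation stops at the C1 aldehyde under nearly neutral conditions that leave the silyl ethers and alkenes intact.

Step 9
Reactants: 14 (4E,6S,7E)-4-(TBDPSOCH2)-6-(TESO)nona-4,7-dienal; 15 (triphenylphosphoranylidene)acetaldehyde
Product: 16 (2E,6E,8S,9E)-6-(TBDPSOCH2)-8-(TESO)undeca-2,6,9-trienal
Conditions: toluene, 50 °C
Reagents that add atoms: none
Why: Wittig olefination with this stabilised ylide adds C10 and C14 and gives the (E)-enal.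

Step 10
Reactants: 16 (2E,6E,8S,9E)-6-(TBDPSOCH2)-8-(TESO)undeca-2,6,9-trienal
Product: 17 (2Z,6E,8S,9E)-2-iodo-6-(TBDPSOCH2)-8-(TESO)undeca-2,6,9-trienal
Conditions: I2, K2CO3, DMAP (20 mol %), THF/H2O 1:1, rt
Reagents that add atoms: iodine, II
Why: This Baylis–Hillman-type α-iodination (DMAP conjugate addition, enolate iodination, E1cB loss of DMAP) acts only on the electron-poor enal and keeps the CHO group trans to the chain, which gives the (Z)-iodoenal.

Step 11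
Reactants: 17 (2Z,6E,8S,9E)-2-iodo-6-(TBDPSOCH2)-8-(TESO)undeca-2,6,9-trienal
Product: 18 (2Z,6E,8S,9E)-2-iodo-6-(TBDPSOCH2)-8-(TESO)undeca-2,6,9-trien-1-ol
Conditions: NaBH4, CeCl3·7H2O, MeOH, −78 to −40 °C
Reagents that add atoms: none
Why: Luche reduction gives clean 1,2-reduction of the aldehyde without touching the alkenyl iodide or its geometry.

Step 12
Reactants: 18 (2Z,6E,8S,9E)-2-iodo-6-(TBDPSOCH2)-8-(TESO)undeca-2,6,9-trien-1-ol
Product: 19 (2Z,6E,8S,9E)-1-(TBDPSO)-2-iodo-6-(TBDPSOCH2)-8-(TESO)undeca-2,6,9-triene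
Conditions: TBDPSCl, imidazole, CH2Cl2, rt
Reagents that add atoms: tert-butyl(chloro)diphenylsilane (TBDPSCl), CC(C)(C)[Si](Cl)(c1ccccc1)c1ccccc1
Why: O-silylation gives C14–O the same robust protection as C15–O, so one final operation frees both.

Step 13
Reactants: 19 (2Z,6E,8S,9E)-1-(TBDPSO)-2-iodo-6-(TBDPSOCH2)-8-(TESO)undeca-2,6,9-triene
Product: 20 (2E,4S,5E,9Z)-11-(TBDPSO)-10-iodo-6-(TBDPSOCH2)undeca-2,5,9-trien-4-ol
Conditions: HF·pyridine, pyridine, THF, 0 °C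
Reagents that add atoms: none
Why: This desilylation is selective because buffered HF·pyridine cleaves a secondary TES ether far faster than primary TBDPS ethers, and the C6–O bond is never broken.

Step 14
Reactants: 21 ethyl 2-(hydroxymethyl)acrylate
Product: 22 ethyl 2-(TBSOCH2)acrylate
Conditions: TBSCl, imidazole, CH2Cl2, 0 °C to rt
Reagents that add atoms: tert-butyl(chloro)dimethylsilane (TBSCl), CC(C)(C)[Si](C)(C)Cl
Why: O-silylation masks the future C13 oxygen during ester hydrolysis, coupling and metathesis.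

Step 15
Reactants: 22 ethyl 2-(TBSOCH2)acrylate
Product: 23 2-(TBSOCH2)acrylic acid
Conditions: LiOH, THF/H2O, 0 °C to rt; then 1 M HCl to pH 4, 0 °C
Reagents that add atoms: lithium hydroxide, [Li+].[OH-]
Why: Saponification of the unhindered ethyl ester proceeds under conditions the primary TBS ether tolerates, provided acidification is careful.

Step 16
Reactants: 20 (2E,4S,5E,9Z)-11-(TBDPSO)-10-iodo-6-(TBDPSOCH2)undeca-2,5,9-trien-4-ol; 23 2-(TBSOCH2)acrylic acid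
Product: 25 (2E,4S,5E,9Z)-11-(TBDPSO)-10-iodo-6-(TBDPSOCH2)undeca-2,5,9-trien-4-yl 2-(TBSOCH2)acrylate, via O-acylisourea 24 (not isolated)
Conditions: DCC, DMAP (20 mol %), CH2Cl2, 0 °C to rt
Reagents that add atoms: none
Why: Steglich esterification acylates the oxygen atom, so C6 keeps its configuration.

Step 17
Reactants: 25 (2E,4S,5E,9Z)-11-(TBDPSO)-10-iodo-6-(TBDPSOCH2)undeca-2,5,9-trien-4-yl 2-(TBSOCH2)acrylate
Product: 26 (5R)-3-(TBSOCH2)-5-[(1E,5Z)-7-(TBDPSO)-6-iodo-2-(TBDPSOCH2)hepta-1,5-dien-1-yl]furan-2(5H)-one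
Conditions: second-generation Grubbs catalyst (5–10 mol %), toluene (5 mM), 80 °C
Reagents that add atoms: none
Why: In this ring-closing metathesis the ruthenium carbene loads at the disubstituted propenyl group and closes the five-membered ring onto the acrylate (C7=C11) with loss of propene, while the trisubstituted alkene and the alkenyl iodide are inert and C6 is unchanged.

Step 18
Reactants: 26 (5R)-3-(TBSOCH2)-5-[(1E,5Z)-7-(TBDPSO)-6-iodo-2-(TBDPSOCH2)hepta-1,5-dien-1-yl]furan-2(5H)-one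
Product: 27 (5R)-3-(hydroxymethyl)-5-[(1E,5Z)-7-(TBDPSO)-6-iodo-2-(TBDPSOCH2)hepta-1,5-dien-1-yl]furan-2(5H)-one
Conditions: HF·pyridine, pyridine, THF, 0 °C to rt
Reagents that add atoms: none
Why: This desilylation is selective because the primary allylic TBS ether falls much faster than TBDPS under acidic fluoride, and no strong base reaches the epimerisable C6–H.

Step 19
Reactants: 27 (5R)-3-(hydroxymethyl)-5-[(1E,5Z)-7-(TBDPSO)-6-iodo-2-(TBDPSOCH2)hepta-1,5-dien-1-yl]furan-2(5H)-one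
Product: 28 (5R)-3-(bromomethyl)-5-[(1E,5Z)-7-(TBDPSO)-6-iodo-2-(TBDPSOCH2)hepta-1,5-dien-1-yl]furan-2(5H)-one
Conditions: CBr4, PPh3, CH2Cl2, −20 to 0 °C
Reagents that add atoms: tetrabromomethane, BrC(Br)(Br)Br
Why: The Appel reaction turns the primary allylic alcohol into the bromide under neutral conditions.

Step 20 (key step)
Reactants: 28 (5R)-3-(bromomethyl)-5-[(1E,5Z)-7-(TBDPSO)-6-iodo-2-(TBDPSOCH2)hepta-1,5-dien-1-yl]furan-2(5H)-one; 29 (tert-butyldimethylsilyloxy)acetaldehyde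
Product: 31 (4R,5R)-4-[(1R)-2-(TBSO)-1-hydroxyethyl]-5-[(1E,5Z)-7-(TBDPSO)-6-iodo-2-(TBDPSOCH2)hepta-1,5-dien-1-yl]-3-methylideneoxolan-2-one, via allylzinc bromide 30 (not isolated)
Conditions: Zn dust, THF/sat. aq NH4Cl, 0 °C to rt
Reagents that add atoms: none
Why: In this zinc Barbier carbonyl allylation zinc inserts only into the allylic carbon–bromine bond, and the ring-locked E-type allylzinc reacts at C7 through a closed chair transition state on the butenolide face opposite the C6 side chain (6,7-trans lactone) with the aldehyde substituent equatorial (7,8-anti in the crotylation sense), which sets C7 and C8 as in the target and moves the double bond to the exocyclic C11=C13 position.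

Step 21
Reactants: 31 (4R,5R)-4-[(1R)-2-(TBSO)-1-hydroxyethyl]-5-[(1E,5Z)-7-(TBDPSO)-6-iodo-2-(TBDPSOCH2)hepta-1,5-dien-1-yl]-3-methylideneoxolan-2-one; 32 (S)-2-methylbutanoic acid
Product: 34 (1R)-2-(TBSO)-1-{(2R,3S)-2-[(1E,5Z)-7-(TBDPSO)-6-iodo-2-(TBDPSOCH2)hepta-1,5-dien-1-yl]-4-methylidene-5-oxooxolan-3-yl}ethyl (2S)-2-methylbutanoate, via O-acylisourea 33 (not isolated)
Conditions: DCC, DMAP (30 mol %), CH2Cl2, 0 °C to rt
Reagents that add atoms: none
Why: Steglich esterification acylates O8 with retention at C8 and brings in the (2S) side-chain centre from the commercial acid, and doing it at once blocks translactonisation to the 8,12-olide.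

Step 22
Reactants: 34 (1R)-2-(TBSO)-1-{(2R,3S)-2-[(1E,5Z)-7-(TBDPSO)-6-iodo-2-(TBDPSOCH2)hepta-1,5-dien-1-yl]-4-methylidene-5-oxooxolan-3-yl}ethyl (2S)-2-methylbutanoate
Product: 35 (1R)-2-hydroxy-1-{(2R,3S)-2-[(1E,5Z)-7-(TBDPSO)-6-iodo-2-(TBDPSOCH2)hepta-1,5-dien-1-yl]-4-methylidene-5-oxooxolan-3-yl}ethyl (2S)-2-methylbutanoate
Conditions: HF·pyridine, pyridine, THF, 0 °C
Reagents that add atoms: none
Why: Selective desilylation of the primary TBS ether in a slightly acidic medium leaves the TBDPS ethers in place and keeps the base-catalysed O8 to O9 acyl shift slow.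

Step 23
Reactants: 35 (1R)-2-hydroxy-1-{(2R,3S)-2-[(1E,5Z)-7-(TBDPSO)-6-iodo-2-(TBDPSOCH2)hepta-1,5-dien-1-yl]-4-methylidene-5-oxooxolan-3-yl}ethyl (2S)-2-methylbutanoate
Product: 36 (1R)-2-oxo-1-{(2R,3S)-2-[(1E,5Z)-7-(TBDPSO)-6-iodo-2-(TBDPSOCH2)hepta-1,5-dien-1-yl]-4-methylidene-5-oxooxolan-3-yl}ethyl (2S)-2-methylbutanoate
Conditions: Dess–Martin periodinane, CH2Cl2, 0 °C to rt, used at once
Reagents that add atoms: none
Why: Dess–Martin oxidation gives the α-acyloxy aldehyde (C9) without base, so C8 is not epimerised.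

Step 24
Reactants: 36 (1R)-2-oxo-1-{(2R,3S)-2-[(1E,5Z)-7-(TBDPSO)-6-iodo-2-(TBDPSOCH2)hepta-1,5-dien-1-yl]-4-methylidene-5-oxooxolan-3-yl}ethyl (2S)-2-methylbutanoate
Product: 38 (1(10)Z,4E,6R,7S,8R,9S)-14,15-bis(TBDPSO)-9-hydroxy-8-[(2S)-2-methylbutanoyloxy]germacra-1(10),4,11(13)-trien-12,6-olide, via alkenylchromium dichloride 37 (not isolated)
Conditions: CrCl2 (12 equiv), NiCl2 (0.1 equiv), DMSO/THF, 2 mM, slow addition of 36, rt
Reagents that add atoms: none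
Why: In this Nozaki–Hiyama–Kishi macrocyclisation zerovalent nickel inserts into the alkenyl iodide with retention and, after transmetalation to trivalent chromium, the alkenyl group adds to the aldehyde anti to the C8–O bond (polar Felkin–Anh), which gives the 8,9-anti (9S) alcohol and a ring-cis C1=C10 while tolerating the esters and the α-methylene lactone.

Step 25
Reactants: 38 (1(10)Z,4E,6R,7S,8R,9S)-14,15-bis(TBDPSO)-9-hydroxy-8-[(2S)-2-methylbutanoyloxy]germacra-1(10),4,11(13)-trien-12,6-olide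
Product: 39 (1(10)Z,4E,6R,7S,8R,9S)-9-acetoxy-14,15-bis(TBDPSO)-8-[(2S)-2-methylbutanoyloxy]germacra-1(10),4,11(13)-trien-12,6-olide
Conditions: Ac2O, pyridine, DMAP (cat.), CH2Cl2, 0 °C
Reagents that add atoms: acetic anhydride, CC(=O)OC(C)=O
Why: DMAP-catalysed O-acetylation proceeds with retention at C9 and is fast enough to outrun acyl migration.

Step 26
Reactants: 39 (1(10)Z,4E,6R,7S,8R,9S)-9-acetoxy-14,15-bis(TBDPSO)-8-[(2S)-2-methylbutanoyloxy]germacra-1(10),4,11(13)-trien-12,6-olide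
Product: 40 (3aS,4R,5S,6Z,10E,11aR)-5-acetoxy-6,10-bis(hydroxymethyl)-3-methylidene-2-oxo-2,3,3a,4,5,8,9,11a-octahydrocyclodeca[b]furan-4-yl (2S)-2-methylbutanoate (target)
Conditions: HF·pyridine (excess), THF, 0 °C to rt, polyethylene vessel
Reagents that add atoms: none
Why: Global desilylation with acidic fluoride frees both primary allylic alcohols without the basic conditions that would trigger acyl migration or attack on the α-methylene lactone.

## Compound list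
1 | propargyl alcohol | C#CCO | starting material
2 | tert-butyl(diphenyl)(prop-2-yn-1-yloxy)silane | C#CCO[Si](c1ccccc1)(c1ccccc1)C(C)(C)C | intermediate
3 | (E)-crotonaldehyde | C/C=C/C=O | starting material
4 | lithium acetylide of 2 | [Li]C#CCO[Si](c1ccccc1)(c1ccccc1)C(C)(C)C | intermediate
5 | racemic (E)-1-(TBDPSO)hept-5-en-2-yn-4-ol | C/C=C/C(O)C#CCO[Si](c1ccccc1)(c1ccccc1)C(C)(C)C | intermediate
6 | (4S,5E)-1-(TBDPSO)hept-5-en-2-yn-4-ol | C/C=C/[C@H](O)C#CCO[Si](c1ccccc1)(c1ccccc1)C(C)(C)C | intermediate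
7 | sodium cyclic alkenylalanate (O6–Al–C4 five-membered ring, two 2-methoxyethoxy ligands) | C/C=C/[C@@H]1O[Al-](OCCOC)(OCCOC)C(CO[Si](c2ccccc2)(c2ccccc2)C(C)(C)C)=C1.[Na+] | intermediate
8 | (2E,4S,5Z)-7-(TBDPSO)-6-iodohepta-2,5-dien-4-ol | C/C=C/[C@H](O)/C=C(/CO[Si](c1ccccc1)(c1ccccc1)C(C)(C)C)I | intermediate
9 | (2E,4S,5Z)-7-(TBDPSO)-6-iodo-4-(TESO)hepta-2,5-diene | C/C=C/[C@H](O[Si](CC)(CC)CC)/C=C(/CO[Si](c1ccccc1)(c1ccccc1)C(C)(C)C)I | intermediate
10 | allyl acetate | C=CCOC(C)=O | starting material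
11 | B-(3-acetoxypropyl)-9-borabicyclo[3.3.1]nonane | CC(=O)OCCCB1C2CCCC1CCC2 | intermediate
12 | (4E,6S,7E)-4-(TBDPSOCH2)-6-(TESO)nona-4,7-dien-1-yl acetate | C/C=C/[C@H](O[Si](CC)(CC)CC)/C=C(/CO[Si](c1ccccc1)(c1ccccc1)C(C)(C)C)CCCOC(C)=O | intermediate
13 | (4E,6S,7E)-4-(TBDPSOCH2)-6-(TESO)nona-4,7-dien-1-ol | C/C=C/[C@H](O[Si](CC)(CC)CC)/C=C(/CO[Si](c1ccccc1)(c1ccccc1)C(C)(C)C)CCCO | intermediate
14 | (4E,6S,7E)-4-(TBDPSOCH2)-6-(TESO)nona-4,7-dienal | C/C=C/[C@H](O[Si](CC)(CC)CC)/C=C(/CO[Si](c1ccccc1)(c1ccccc1)C(C)(C)C)CCC=O | intermediate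
15 | (triphenylphosphoranylidene)acetaldehyde | O=CC=P(c1ccccc1)(c1ccccc1)c1ccccc1 | starting material
16 | (2E,6E,8S,9E)-6-(TBDPSOCH2)-8-(TESO)undeca-2,6,9-trienal | C/C=C/[C@H](O[Si](CC)(CC)CC)/C=C(/CO[Si](c1ccccc1)(c1ccccc1)C(C)(C)C)CC/C=C/C=O | intermediate
17 | (2Z,6E,8S,9E)-2-iodo-6-(TBDPSOCH2)-8-(TESO)undeca-2,6,9-trienal | C/C=C/[C@H](O[Si](CC)(CC)CC)/C=C(/CO[Si](c1ccccc1)(c1ccccc1)C(C)(C)C)CC/C=C(/C=O)I | intermediate
18 | (2Z,6E,8S,9E)-2-iodo-6-(TBDPSOCH2)-8-(TESO)undeca-2,6,9-trien-1-ol | C/C=C/[C@H](O[Si](CC)(CC)CC)/C=C(/CO[Si](c1ccccc1)(c1ccccc1)C(C)(C)C)CC/C=C(/CO)I | intermediate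
19 | (2Z,6E,8S,9E)-1-(TBDPSO)-2-iodo-6-(TBDPSOCH2)-8-(TESO)undeca-2,6,9-triene | C/C=C/[C@H](O[Si](CC)(CC)CC)/C=C(/CO[Si](c1ccccc1)(c1ccccc1)C(C)(C)C)CC/C=C(/CO[Si](c1ccccc1)(c1ccccc1)C(C)(C)C)I | intermediate
20 | (2E,4S,5E,9Z)-11-(TBDPSO)-10-iodo-6-(TBDPSOCH2)undeca-2,5,9-trien-4-ol | C/C=C/[C@H](O)/C=C(/CO[Si](c1ccccc1)(c1ccccc1)C(C)(C)C)CC/C=C(/CO[Si](c1ccccc1)(c1ccccc1)C(C)(C)C)I | intermediate
21 | ethyl 2-(hydroxymethyl)acrylate | C=C(CO)C(=O)OCC | starting material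
22 | ethyl 2-(TBSOCH2)acrylate | C=C(CO[Si](C)(C)C(C)(C)C)C(=O)OCC | intermediate
23 | 2-(TBSOCH2)acrylic acid | C=C(CO[Si](C)(C)C(C)(C)C)C(=O)O | intermediate
24 | O-acylisourea from 23 and DCC | C=C(CO[Si](C)(C)C(C)(C)C)C(=O)OC(=NC1CCCCC1)NC1CCCCC1 | intermediate
25 | (2E,4S,5E,9Z)-11-(TBDPSO)-10-iodo-6-(TBDPSOCH2)undeca-2,5,9-trien-4-yl 2-(TBSOCH2)acrylate | C/C=C/[C@H](OC(=O)C(=C)CO[Si](C)(C)C(C)(C)C)/C=C(/CO[Si](c1ccccc1)(c1ccccc1)C(C)(C)C)CC/C=C(/CO[Si](c1ccccc1)(c1ccccc1)C(C)(C)C)I | intermediate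
26 | (5R)-3-(TBSOCH2)-5-[(1E,5Z)-7-(TBDPSO)-6-iodo-2-(TBDPSOCH2)hepta-1,5-dien-1-yl]furan-2(5H)-one | O=C1O[C@@H](C=C1CO[Si](C)(C)C(C)(C)C)/C=C(/CO[Si](c1ccccc1)(c1ccccc1)C(C)(C)C)CC/C=C(/CO[Si](c1ccccc1)(c1ccccc1)C(C)(C)C)I | intermediate
27 | (5R)-3-(hydroxymethyl) analogue of 26 | O=C1O[C@@H](C=C1CO)/C=C(/CO[Si](c1ccccc1)(c1ccccc1)C(C)(C)C)CC/C=C(/CO[Si](c1ccccc1)(c1ccccc1)C(C)(C)C)I | intermediate
28 | (5R)-3-(bromomethyl) analogue of 26 | O=C1O[C@@H](C=C1CBr)/C=C(/CO[Si](c1ccccc1)(c1ccccc1)C(C)(C)C)CC/C=C(/CO[Si](c1ccccc1)(c1ccccc1)C(C)(C)C)I | intermediate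
29 | (tert-butyldimethylsilyloxy)acetaldehyde | O=CCO[Si](C)(C)C(C)(C)C | starting material
30 | allylzinc bromide from 28 | O=C1O[C@@H](C=C1C[Zn]Br)/C=C(/CO[Si](c1ccccc1)(c1ccccc1)C(C)(C)C)CC/C=C(/CO[Si](c1ccccc1)(c1ccccc1)C(C)(C)C)I | intermediate
31 | (4R,5R)-4-[(1R)-2-(TBSO)-1-hydroxyethyl]-5-[(1E,5Z)-7-(TBDPSO)-6-iodo-2-(TBDPSOCH2)hepta-1,5-dien-1-yl]-3-methylideneoxolan-2-one | C=C1C(=O)O[C@H](/C=C(/CO[Si](c2ccccc2)(c2ccccc2)C(C)(C)C)CC/C=C(/CO[Si](c2ccccc2)(c2ccccc2)C(C)(C)C)I)[C@H]1[C@@H](O)CO[Si](C)(C)C(C)(C)C | intermediate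
32 | (S)-2-methylbutanoic acid | CC[C@H](C)C(=O)O | starting material
33 | O-acylisourea from 32 and DCC | CC[C@H](C)C(=O)OC(=NC1CCCCC1)NC1CCCCC1 | intermediate
34 | C8 (2S)-2-methylbutanoate of 31 (6R,7S,8R; C9–OTBS) | C=C1C(=O)O[C@H](/C=C(/CO[Si](c2ccccc2)(c2ccccc2)C(C)(C)C)CC/C=C(/CO[Si](c2ccccc2)(c2ccccc2)C(C)(C)C)I)[C@H]1[C@@H](OC(=O)[C@@H](C)CC)CO[Si](C)(C)C(C)(C)C | intermediate
35 | C9 primary alcohol from 34 | C=C1C(=O)O[C@H](/C=C(/CO[Si](c2ccccc2)(c2ccccc2)C(C)(C)C)CC/C=C(/CO[Si](c2ccccc2)(c2ccccc2)C(C)(C)C)I)[C@H]1[C@@H](OC(=O)[C@@H](C)CC)CO | intermediate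
36 | C9 aldehyde from 35 | C=C1C(=O)O[C@H](/C=C(/CO[Si](c2ccccc2)(c2ccccc2)C(C)(C)C)CC/C=C(/CO[Si](c2ccccc2)(c2ccccc2)C(C)(C)C)I)[C@H]1[C@@H](OC(=O)[C@@H](C)CC)C=O | intermediate
37 | C10 alkenylchromium dichloride from 36 | C=C1C(=O)O[C@H](/C=C(/CO[Si](c2ccccc2)(c2ccccc2)C(C)(C)C)CC/C=C(/CO[Si](c2ccccc2)(c2ccccc2)C(C)(C)C)[Cr](Cl)Cl)[C@H]1[C@@H](OC(=O)[C@@H](C)CC)C=O | intermediate
38 | (1(10)Z,4E,6R,7S,8R,9S)-14,15-bis(TBDPSO)-9-hydroxy-8-[(2S)-2-methylbutanoyloxy]germacra-1(10),4,11(13)-trien-12,6-olide | C=C1C(=O)O[C@@H]2/C=C(/CO[Si](c3ccccc3)(c3ccccc3)C(C)(C)C)CC/C=C(/CO[Si](c3ccccc3)(c3ccccc3)C(C)(C)C)[C@H](O)[C@H](OC(=O)[C@@H](C)CC)[C@@H]12 | intermediate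
39 | 9-O-acetate of 38 | C=C1C(=O)O[C@@H]2/C=C(/CO[Si](c3ccccc3)(c3ccccc3)C(C)(C)C)CC/C=C(/CO[Si](c3ccccc3)(c3ccccc3)C(C)(C)C)[C@H](OC(C)=O)[C@H](OC(=O)[C@@H](C)CC)[C@@H]12 | intermediate
40 | (3aS,4R,5S,6Z,10E,11aR)-5-acetoxy-6,10-bis(hydroxymethyl)-3-methylidene-2-oxo-2,3,3a,4,5,8,9,11a-octahydrocyclodeca[b]furan-4-yl (2S)-2-methylbutanoate | C=C1C(=O)O[C@@H]2/C=C(/CO)CC/C=C(/CO)[C@H](OC(C)=O)[C@H](OC(=O)[C@@H](C)CC)[C@@H]12 | target

## Summary
Total step count: 26.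
Longest linear sequence: 24 (steps 1–13, then 16–26). Steps 14–15 form a two-step branch.

### Steps most likely to fail

**Step 24 (ring closure).** Closing a ten-membered ring competes with oligomerisation, and the C9 ratio depends on the ring conformation as well as on Felkin control. In the fallback, C9 is set by hydride delivery instead of by the C–C bond formation. It sets out from 36. The closure is accepted whatever its C9 ratio. The 9R alcohol 9-epi-38 F6, alone or mixed with 38, is oxidised with Dess–Martin periodinane to the macrocyclic C9 enone F7. Luche reduction (NaBH4, CeCl3·7H2O, MeOH, −78 °C) then delivers hydride from the outer face of the ring, anti to the C8–O bond, and the route is rejoined at 38.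

**Step 20 (key allylation).** The small, unbranched aldehyde 29 could give a lower C8 ratio, and the free C8 alcohol could translactonise. In the fallback, the C8–C9 building block becomes a chiral α-branched aldehyde, and the C9 aldehyde is released later by glycol cleavage. It sets out from 28. The same allylzinc 30 (Zn, THF/aq NH4Cl) is added to (S)-2,3-O-isopropylideneglyceraldehyde F2, whose Felkin preference (8,9-anti) reinforces the chair-controlled addition. This gives the C8 carbinol acetonide adduct F3. Steglich esterification with 32 gives the acetonide ester F4. Warm 80 % aq AcOH removes the acetonide to give the terminal 1,2-diol F5. NaIO4 in THF/H2O cleaves the diol, and the route is rejoined at 36, which also bypasses steps 22 and 23.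

**Step 3 (kinetic resolution).** The slim alkynyl group may lower the rate ratio, and half the material is lost in any case. In the fallback, asymmetric ketone reduction replaces the resolution. It sets out from 5, which is oxidised with MnO2 in CH2Cl2 to (E)-1-(TBDPSO)hept-5-en-2-yn-4-one F1. Midland reduction with (S)-Alpine-Borane (B-isopinocampheyl-9-BBN from (−)-α-pinene, neat, rt) treats the alkynyl group as the small substituent. By analogy with (S)-1-octyn-3-ol it gives the (S)-alcohol, and the route is rejoined at 6.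

## Further compounds
F1 | step 3 | (E)-1-(TBDPSO)hept-5-en-2-yn-4-one | C/C=C/C(=O)C#CCO[Si](c1ccccc1)(c1ccccc1)C(C)(C)C
F2 | step 20 | (S)-2,3-O-isopropylideneglyceraldehyde | O=C[C@@H]1COC(C)(C)O1
F3 | step 20 | C8 carbinol acetonide adduct | C=C1C(=O)O[C@H](/C=C(/CO[Si](c2ccccc2)(c2ccccc2)C(C)(C)C)CC/C=C(/CO[Si](c2ccccc2)(c2ccccc2)C(C)(C)C)I)[C@H]1[C@@H](O)[C@@H]1COC(C)(C)O1
F4 | step 20 | acetonide ester | C=C1C(=O)O[C@H](/C=C(/CO[Si](c2ccccc2)(c2ccccc2)C(C)(C)C)CC/C=C(/CO[Si](c2ccccc2)(c2ccccc2)C(C)(C)C)I)[C@H]1[C@@H](OC(=O)[C@@H](C)CC)[C@@H]1COC(C)(C)O1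
F5 | step 20 | terminal 1,2-diol | C=C1C(=O)O[C@H](/C=C(/CO[Si](c2ccccc2)(c2ccccc2)C(C)(C)C)CC/C=C(/CO[Si](c2ccccc2)(c2ccccc2)C(C)(C)C)I)[C@H]1[C@@H](OC(=O)[C@@H](C)CC)[C@@H](O)CO
F6 | step 24 | 9-epi-38 | C=C1C(=O)O[C@@H]2/C=C(/CO[Si](c3ccccc3)(c3ccccc3)C(C)(C)C)CC/C=C(/CO[Si](c3ccccc3)(c3ccccc3)C(C)(C)C)[C@@H](O)[C@H](OC(=O)[C@@H](C)CC)[C@@H]12
F7 | step 24 | macrocyclic C9 enone | C=C1C(=O)O[C@@H]2/C=C(/CO[Si](c3ccccc3)(c3ccccc3)C(C)(C)C)CC/C=C(/CO[Si](c3ccccc3)(c3ccccc3)C(C)(C)C)C(=O)[C@H](OC(=O)[C@@H](C)CC)[C@@H]12
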